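X at 12 min, as a share of the L charged, climbs with the charge in the runs so far, and the climb is what we have to extrapolate.

| flask | L | time |
|---|---|---|
| ash | 0.120 M |  |
| elm | 0.0600 M |  |
| larch | 0.240 M |  |
| maple | 0.550 M | 12 min |

| run | time / min | [X] / M |
|---|---|---|
| ash run | 2.0 | 0.0079 |
| ash run | 4.0 | 0.0175 |
| ash run | 6.0 | 0.0239 |
| ash run | 8.0 | 0.0287 |
| ash run | 10 | 0.0320 |
| ash run | 12 | 0.0313 |
| elm run | 2.0 | 0.0014 |
| elm run | 4.0 | 0.0063 |
| elm run | 6.0 | 0.0100 |
| elm run | 8.0 | 0.0103 |
| elm run | 10 | 0.0148 |
| elm run | 12 | 0.0143 |
| larch run | 2.0 | 0.0242 |
| larch run | 4.0 | 0.0471 |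
| larch run | 6.0 | 0.0619 |
| larch run | 8.0 | 0.0695 |
| larch run | 10 | 0.0742 |
| larch run | 12 | 0.0754 |

(scatter of a reading: 0.001 M)

- Overall: L -> X.
- Constant volume, constant temperature.
- An order is taken over about fifteen percent of the charge, up and down.

* the power of [L] that the first rate follows, about the charge of the ash run; measure it at two percent of L made into X (one fixed amount of X, the same in the runs compared)
* X in the maple run at 12 min, as a share of the L charged

1. At 12 min the ash run holds a share 26.1 % and the larch run 31.4 %. We take the larch share as the large part and reckon the rise to maple as a correction, assuming a saturating form: share = ceiling × charge/(charge + K).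

2. On a plot of reciprocal share against reciprocal charge, ash and larch give a slope 0.156 M. So the ceiling is 39.5 % and K is 0.0617 M. We call K the fall-off charge, the charge at which the share stands at half its ceiling; the shape we assume is that of a Lindemann fall-off.

3. For the elm run this gives 19.5 %, less than the 23.8 % read there, with a scatter of 1.67 %. We keep the ash and larch charges for the maple reckoning.

4. Over its first 2.0 min the larch run gains a fraction of its charge of 0.0504 /min. Scaled by the fall-off, the maple run starts at 0.0570 /min. That start line meets our estimate of the maple level, 35.5 %, at 6.23 min, which is our estimate of the knee.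

5. If first rates fall off alike, rate goes as charge²/(charge + K), and the order about the ash charge is 1.34.

The forecast gives 1.25 and 40 %, on the reading “This fits parallel first- and second-order paths.” Our maple share is lower than the forecast's.

The maple run gives 33.0 %, and the order about the ash charge is 1.3.

    2 L ⇌ Q + L (0.9000 /M/min, 4.938 /M/min)
    Q → X (0.8280 /min)
    2 L → Qi (0.09420 /M/min)
    X → Yx (0.05238 /min)

A fit in which the substrate is lost by itself forecasts 35.4 % for maple, above the flask. Now K goes to the elm run. Starting from the ash rate 0.0046 M/min, taken where two percent of the ash L have turned into X, the fall-off form gives 0.00173 M/min for elm, and the elm rate at that same amount of X is 0.0017 M/min.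

Readings and results were generated by integration with constants of no real substance, and the scatter is random.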